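**Retrosynthetic overview**
1. No ring is formed: the pyrrole is bought intact as 3-bromo-1H-pyrrole-2-carbaldehyde, which already fixes the 2-formyl/3-substituent pattern.
2. The C3(pyrrole)–C1'(chain) bond is cut to this bromide plus B-henicosyl-9-BBN (B-alkyl Suzuki–Miyaura coupling).
3. The borane comes from henicos-1-ene by anti-Markovnikov hydroboration.
4. Henicos-1-ene is cut into C18 + C3: octadecylmagnesium chloride plus allyl bromide.

Assumption: the target has a linear C21 (henicosyl) chain and no stereocentre, so it is achiral and there is no enantiomer to control; octadecylmagnesium chloride (0.5 M in THF) and 3-bromo-1H-pyrrole-2-carbaldehyde are taken as catalogue items.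

**Route**

Step 1
Reactants: 1 octadecylmagnesium chloride (0.5 M in THF); 2 allyl bromide (3-bromoprop-1-ene)
Product: 3 henicos-1-ene
Conditions: 2 (1.3 equiv), CuI (2 mol%), THF, 0 °C → rt, 3 h; aq NH4Cl; silica plug (hexanes)
Reagents that add atoms: none
Why: Copper-catalysed Grignard allylation (Kochi-type sp3–sp3 cross-coupling) of a primary alkyl Grignard with the symmetrical allyl electrophile, so SN2 and SN2' give the same terminal alkene, the only side products are inert saturated hydrocarbons, and no stereocentre is formed.

Step 2
Reactants: 3 henicos-1-ene; 4 9-BBN (9-borabicyclo[3.3.1]nonane); 5 3-bromo-1H-pyrrole-2-carbaldehyde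
Product: 7 3-henicosyl-1H-pyrrole-2-carbaldehyde, via B-henicosyl-9-BBN 6 (not isolated)
Conditions: 3 (1.6 equiv), 4 (0.5 M in THF, 1.5 equiv), THF, 0 °C → rt, 12 h; then 3 M aq K3PO4 (4 equiv), 5 (1.0 equiv), Pd(OAc)2 (5 mol%), SPhos (10 mol%), degassed, 65 °C, 12 h; non-oxidative work-up, chromatography
Reagents that add atoms: none
Why: Anti-Markovnikov hydroboration gives the primary alkylborane, and B-alkyl Suzuki–Miyaura coupling then joins it to C3, where zerovalent palladium (formed from Pd(OAc)2) inserts into the C–Br bond activated by the neighbouring formyl group; the alkene is kept in slight excess over 4 so no B–H remains to reduce the aldehyde, the regiochemistry is fixed by the bromide, and no stereocentre arises.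

**Compound list**
1 | octadecylmagnesium chloride | CCCCCCCCCCCCCCCCCC[Mg]Cl | starting material
2 | allyl bromide (3-bromoprop-1-ene) | C=CCBr | starting material
3 | henicos-1-ene | CCCCCCCCCCCCCCCCCCCC=C | intermediate
4 | 9-BBN (9-borabicyclo[3.3.1]nonane) | B1C2CCCC1CCC2 | starting material
5 | 3-bromo-1H-pyrrole-2-carbaldehyde | O=Cc1[nH]ccc1Br | starting material
6 | B-henicosyl-9-BBN (9-henicosyl-9-borabicyclo[3.3.1]nonane) | CCCCCCCCCCCCCCCCCCCCCB1C2CCCC1CCC2 | intermediate
7 | 3-henicosyl-1H-pyrrole-2-carbaldehyde (CNP0217354.0) | CCCCCCCCCCCCCCCCCCCCCc1cc[nH]c1C=O | target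

**Step count and risks**
Total step count: 2. Longest linear sequence: 2 steps (1 → 3 → 7; compounds 2, 4 and 5 enter as bought).

The route has only two steps, so both are ranked rather than three.

Most likely to fail, step 2: the free N–H and the aldehyde of 5 may cause protodebromination, catalyst inhibition by the pyrrolide, or partial aldehyde reduction. The fallback sets out from 5 and comes back at 7. Compound 5 is treated with Boc2O and catalytic DMAP in MeCN at rt to give tert-butyl 3-bromo-2-formyl-1H-pyrrole-1-carboxylate F1, which has no acidic N–H and a more electron-poor C–Br bond. F1 is coupled with borane 6 (made from 3 and 4 as before) using PdCl2(dppf) and aq K3PO4 in THF/DMF at 50 °C to give tert-butyl 2-formyl-3-henicosyl-1H-pyrrole-1-carboxylate F2. TFA in CH2Cl2 at 0 °C → rt then removes the carbamate and gives 7; any Boc already lost in the basic coupling simply delivers 7 early.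

Second, step 1: the waxy hydrocarbon 3 cannot easily be separated from hydrocarbon side products (octadecane, hexatriacontane) if the coupling is incomplete or Wurtz-type coupling is heavy, which upsets the stoichiometry of step 2. The fallback sets out from 1 and comes back at 3, passing through polar, crystallisable intermediates. Compound 1 opens ethylene oxide (catalytic CuI, THF, −30 → 0 °C, then aq NH4Cl) to give icosan-1-ol F3, which is purified by recrystallisation and can also be bought. Dess–Martin periodinane in CH2Cl2 at rt gives icosanal F4. Wittig methylenation with Ph3P=CH2 (from Ph3PCH3Br and KOtBu, THF, 0 °C → rt) gives 3.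

**Further compounds**
F1 | step 2 | tert-butyl 3-bromo-2-formyl-1H-pyrrole-1-carboxylate | CC(C)(C)OC(=O)n1ccc(Br)c1C=O
F2 | step 2 | tert-butyl 2-formyl-3-henicosyl-1H-pyrrole-1-carboxylate | CCCCCCCCCCCCCCCCCCCCCc1ccn(C(=O)OC(C)(C)C)c1C=O
F3 | step 1 | icosan-1-ol | CCCCCCCCCCCCCCCCCCCCO
F4 | step 1 | icosanal | CCCCCCCCCCCCCCCCCCCC=O
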